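**Assumption:** (S)-(+)-linalool of ≥97% ee and Seebach's (2S,5S)-2-tert-butyl-5-methyl-1,3-dioxolan-4-one (from (S)-lactic acid and pivalaldehyde) are taken as purchasable; side-chain carbons carry primed locants (C1' on C2 of the chroman to C12' at the chain end).

## Retrosynthetic overview

1. Target 21 ⇐ desilylation of 20 ⇐ catalyst-controlled reduction of the C7' ketone 19 (sets 7'S).
2. Key bond C4'–C5': ketone homoenolate 17 (β-zincio ketone from cyclopropanol 16) joined to the 1,1-dichloroalkene 10 trans to the chain, then methyl for the remaining chloride (E-alkene).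
3. Cyclopropanol 16 ⇐ Kulinkovich reaction of (R)-hydroxy ester 15 ⇐ Seebach alkylation of lactate dioxolanone 11 with homoprenyl bromide 12 (sets 8'R).
4. Dichloroalkene 10 ⇐ aldehyde 9 ⇐ oxidative cleavage of the prenyl chroman 7.
5. Rings: the benzene ring is bought; the only ring closed is the dihydropyran ring of 7, by Pd C–O closure of tertiary alcohol 6, made from (S)-linalool and aryl bromide 3 (C2 from linalool); the cyclopropane of 16 is formed in step 8 and opened in step 9.

## Route

Step 1
Reactants: 1 3-bromo-5-methylphenol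
Product: 2 3-bromo-4-chloro-5-methylphenol
Conditions: SO2Cl2 (1.05 equiv), Ph2S (5 mol %), AlCl3 (5 mol %), CH2Cl2, 0 °C → rt
Reagents that add atoms: sulfuryl chloride O=S(=O)(Cl)Cl
Why: Electrophilic aromatic chlorination in which the hydroxyl group directs para and the sulfide/AlCl3-modified reagent is para-selective (as in the chlorination of 3,5-dimethylphenol), so chlorine enters between Br and CH3.

Step 2
Reactants: 2 3-bromo-4-chloro-5-methylphenol
Product: 3 (3-bromo-4-chloro-5-methylphenoxy)triisopropylsilane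
Conditions: iPr3SiCl, imidazole, DMF, rt
Reagents that add atoms: chlorotriisopropylsilane CC(C)[Si](Cl)(C(C)C)C(C)C
Why: Standard imidazole-promoted silylation gives a TIPS aryl ether that survives bases, organometallics and hydrides and is removed by fluoride at the end.

Step 3
Reactants: 4 (S)-linalool; 3 (3-bromo-4-chloro-5-methylphenoxy)triisopropylsilane
Product: 6 (3S)-1-[2-chloro-3-methyl-5-(triisopropylsilyloxy)phenyl]-3,7-dimethyloct-6-en-3-ol, via alkylborane 5 (not isolated)
Conditions: 9-BBN (1.5 equiv), THF, 0 °C → rt; then 3 (0.9 equiv), PdCl2(dppf) (5 mol %), 3 M aq. K3PO4, DMF, 60 °C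
Reagents that add atoms: none
Why: 9-BBN hydroborates only the monosubstituted vinyl group (anti-Markovnikov, trisubstituted alkene untouched) and the B-alkyl Suzuki–Miyaura coupling takes place at C–Br and not at the flanked C–Cl, while the carbinol stereocentre of linalool (future C2) is not involved.

Step 4
Reactants: 6 (3S)-1-[2-chloro-3-methyl-5-(triisopropylsilyloxy)phenyl]-3,7-dimethyloct-6-en-3-ol
Product: 7 triisopropyl{[(2S)-2,8-dimethyl-2-(4-methylpent-3-en-1-yl)chroman-6-yl]oxy}silane
Conditions: Pd(OAc)2 (5 mol %), 2-(di-tert-butylphosphino)-1,1'-binaphthyl (6 mol %), Cs2CO3, toluene, 90 °C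
Reagents that add atoms: none
Why: Intramolecular Buchwald-type palladium-catalysed aryl etherification of a tertiary alkoxide (no β-hydride pathway) closes the six-membered ring, and because the carbinol C–O bond is kept the (S) configuration at C2 is retained.

Step 5
Reactants: 7 triisopropyl{[(2S)-2,8-dimethyl-2-(4-methylpent-3-en-1-yl)chroman-6-yl]oxy}silane
Product: 9 3-[(2R)-2,8-dimethyl-6-(triisopropylsilyloxy)chroman-2-yl]propanal, via diol 8 (not isolated)
Conditions: OsO4 (2 mol %), NaIO4 (4 equiv), 2,6-lutidine, dioxane–H2O (3:1), rt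
Reagents that add atoms: osmium tetroxide O=[Os](=O)(=O)=O (delivers the oxygen, regenerated by periodate); sodium periodate [Na+].[O-]I(=O)(=O)=O
Why: Lemieux–Johnson oxidation (catalytic dihydroxylation, then periodate glycol cleavage) cuts the only alkene to the C3' aldehyde without touching the electron-rich arene; the descriptor at C2 changes to R by priority rules only.

Step 6
Reactants: 9 3-[(2R)-2,8-dimethyl-6-(triisopropylsilyloxy)chroman-2-yl]propanal
Product: 10 {[(2S)-2-(4,4-dichlorobut-3-en-1-yl)-2,8-dimethylchroman-6-yl]oxy}triisopropylsilane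
Conditions: PPh3 (3 equiv), BrCCl3 (1.5 equiv), MeCN, 0 °C → rt
Reagents that add atoms: bromotrichloromethane ClC(Cl)(Cl)Br
Why: Ramirez-type Wittig dichloromethylenation with Ph3P=CCl2 generated in the flask converts the aldehyde into the 1,1-dichloroalkene under neutral conditions.

Step 7
Reactants: 11 (2S,5S)-2-tert-butyl-5-methyl-1,3-dioxolan-4-one; 12 5-bromo-2-methylpent-2-ene
Product: 15 methyl (2R)-2-hydroxy-2,6-dimethylhept-5-enoate, via lithium enolate 13 (not isolated), via alkylated dioxolanone 14 (not isolated)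
Conditions: LiN(iPr)2 (1.1 equiv), THF, −78 °C; 12 (1.5 equiv), DMPU, −78 → −30 °C; then MeOH, NaOMe (0.3 equiv), 0 °C → rt
Reagents that add atoms: methanol CO
Why: Seebach self-regeneration of stereocentres, in which the enolate is alkylated on the face anti to the tert-butyl group (net retention) to set the quaternary (R) carbinol that becomes C8', and methoxide-catalysed methanolysis then releases the methyl ester.

Step 8
Reactants: 15 methyl (2R)-2-hydroxy-2,6-dimethylhept-5-enoate
Product: 16 1-[(2R)-2-hydroxy-6-methylhept-5-en-2-yl]cyclopropan-1-ol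
Conditions: EtMgBr (4.5 equiv, slow addition), Ti(OiPr)4 (1.1 equiv), THF, 0 °C → rt; sat. aq. NH4Cl
Reagents that add atoms: ethylmagnesium bromide CC[Mg]Br
Why: Kulinkovich cyclopropanation, in which the titanacyclopropane acts as a 1,2-dicarbanion towards the ester carbonyl (the free tertiary hydroxyl is carried as its alkoxide with one extra equivalent of Grignard reagent), supplies C5' and C6' without touching C8'.

Step 9
Reactants: 16 1-[(2R)-2-hydroxy-6-methylhept-5-en-2-yl]cyclopropan-1-ol; 10 {[(2S)-2-(4,4-dichlorobut-3-en-1-yl)-2,8-dimethylchroman-6-yl]oxy}triisopropylsilane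
Product: 19 (3E,8R)-1-[(2S)-2,8-dimethyl-6-(triisopropylsilyloxy)chroman-2-yl]-8-hydroxy-4,8,12-trimethyltrideca-3,11-dien-7-one, via zinc homoenolate 17 (not isolated), via chloroalkene 18 (not isolated)
Conditions: 16 (1.3 equiv), Et2Zn (2.2 equiv per 16), THF–DMSO (4:1), 0 °C → rt; then 10, PdCl2(DPEphos) (5 mol %), 45 °C; then Me2Zn (3 equiv), Pd(PtBu3)2 (5 mol %), 60 °C; sat. aq. NH4Cl
Reagents that add atoms: dimethylzinc C[Zn]C
Why: Proposed new method: Et2Zn turns diol 16 into its zinc alkoxides and strain-driven β-carbon elimination of the zinc cyclopropoxide gives the β-zincio ketone 17 (a ketone homoenolate, nucleophilic at C5'), zerovalent palladium inserts selectively into the C–Cl bond of 10 that is trans to the alkyl chain (the less hindered one), transmetalation and reductive elimination join C5' to C4' to give the (Z)-chloroalkene 18, and the remaining chloride is then exchanged for methyl with retention, so the C3'=C4' double bond is formed as the E isomer and the quaternary C8' centre is untouched; the closest known reaction types are the trans-selective Negishi mono-alkylation of 1,1-dichloroalkenes with alkylzincs followed by methylation, and palladium-catalysed couplings of zinc homoenolates made from cyclopropanols with Et2Zn.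

Step 10
Reactants: 19 (3E,8R)-1-[(2S)-2,8-dimethyl-6-(triisopropylsilyloxy)chroman-2-yl]-8-hydroxy-4,8,12-trimethyltrideca-3,11-dien-7-one
Product: 20 (3E,7S,8R)-1-[(2S)-2,8-dimethyl-6-(triisopropylsilyloxy)chroman-2-yl]-4,8,12-trimethyltrideca-3,11-diene-7,8-diol
Conditions: (R)-2-methyl-CBS-oxazaborolidine (1.0 equiv), catecholborane (3 equiv), toluene, −78 → −40 °C; MeOH, then aq. potassium sodium tartrate (KNaC4H4O6)
Reagents that add atoms: none
Why: Corey–Bakshi–Shibata reduction, in which the (R)-oxazaborolidine treats the fully substituted C8' as the large and C6'H2 as the small ketone substituent and delivers hydride to the face that gives 7'S (the substrate bias of Me versus CH2 at C8' is weak, so the catalyst decides), while catecholborane leaves the alkenes alone.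

Step 11
Reactants: 20 (3E,7S,8R)-1-[(2S)-2,8-dimethyl-6-(triisopropylsilyloxy)chroman-2-yl]-4,8,12-trimethyltrideca-3,11-diene-7,8-diol
Product: 21 (2S)-2-[(3E,7S,8R)-7,8-dihydroxy-4,8,12-trimethyltrideca-3,11-dien-1-yl]-2,8-dimethylchroman-6-ol
Conditions: tetrabutylammonium fluoride (1.2 equiv), THF, 0 °C, argon; sat. aq. NH4Cl
Reagents that add atoms: none
Why: Fluoride-induced cleavage of the aryl silyl ether under non-acidic conditions frees the phenol without risking acid-promoted cyclisation of the tertiary alcohol onto the terminal alkene.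

## Compound list

1 | 3-bromo-5-methylphenol | Cc1cc(O)cc(Br)c1 | starting material
2 | 3-bromo-4-chloro-5-methylphenol | Cc1cc(O)cc(Br)c1Cl | intermediate
3 | (3-bromo-4-chloro-5-methylphenoxy)triisopropylsilane | Cc1cc(O[Si](C(C)C)(C(C)C)C(C)C)cc(Br)c1Cl | intermediate
4 | (S)-(+)-linalool, (3S)-3,7-dimethylocta-1,6-dien-3-ol | C=C[C@@](C)(O)CCC=C(C)C | starting material
5 | 9-[(3R)-3-hydroxy-3,7-dimethyloct-6-en-1-yl]-9-borabicyclo[3.3.1]nonane (same spatial arrangement as 4; shown with free OH) | C1CCC2CCCC1B2CC[C@@](C)(O)CCC=C(C)C | intermediate (not isolated)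
6 | (3S)-1-[2-chloro-3-methyl-5-(triisopropylsilyloxy)phenyl]-3,7-dimethyloct-6-en-3-ol | Cc1cc(O[Si](C(C)C)(C(C)C)C(C)C)cc(CC[C@@](C)(O)CCC=C(C)C)c1Cl | intermediate
7 | triisopropyl{[(2S)-2,8-dimethyl-2-(4-methylpent-3-en-1-yl)chroman-6-yl]oxy}silane | CC(C)=CCC[C@@]1(C)CCc2cc(O[Si](C(C)C)(C(C)C)C(C)C)cc(C)c2O1 | intermediate
8 | 5-[(2R)-2,8-dimethyl-6-(triisopropylsilyloxy)chroman-2-yl]-2-methylpentane-2,3-diol (both C3 epimers) | CC(C)(O)C(O)CC[C@@]1(C)CCc2cc(O[Si](C(C)C)(C(C)C)C(C)C)cc(C)c2O1 | intermediate (not isolated)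
9 | 3-[(2R)-2,8-dimethyl-6-(triisopropylsilyloxy)chroman-2-yl]propanal | O=CCC[C@@]1(C)CCc2cc(O[Si](C(C)C)(C(C)C)C(C)C)cc(C)c2O1 | intermediate
10 | {[(2S)-2-(4,4-dichlorobut-3-en-1-yl)-2,8-dimethylchroman-6-yl]oxy}triisopropylsilane | ClC(Cl)=CCC[C@@]1(C)CCc2cc(O[Si](C(C)C)(C(C)C)C(C)C)cc(C)c2O1 | intermediate
11 | (2S,5S)-2-tert-butyl-5-methyl-1,3-dioxolan-4-one (cis) | C[C@@H]1O[C@H](C(C)(C)C)OC1=O | starting material
12 | 5-bromo-2-methylpent-2-ene | CC(C)=CCCBr | starting material
13 | lithium (2S)-2-tert-butyl-5-methyl-1,3-dioxol-4-olate | CC1=C(O[Li])O[C@@H](C(C)(C)C)O1 | intermediate (not isolated)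
14 | (2S,5R)-2-tert-butyl-5-methyl-5-(4-methylpent-3-en-1-yl)-1,3-dioxolan-4-one | C[C@]1(CCC=C(C)C)O[C@H](C(C)(C)C)OC1=O | intermediate (not isolated)
15 | methyl (2R)-2-hydroxy-2,6-dimethylhept-5-enoate | COC(=O)[C@](C)(O)CCC=C(C)C | intermediate
16 | 1-[(2R)-2-hydroxy-6-methylhept-5-en-2-yl]cyclopropan-1-ol | OC1(CC1)[C@](C)(O)CCC=C(C)C | intermediate
17 | ethyl{(4R)-4-[(ethylzincio)oxy]-4,8-dimethyl-3-oxonon-7-en-1-yl}zinc (idealised monomer) | CC[Zn]CCC(=O)[C@](C)(O[Zn]CC)CCC=C(C)C | intermediate (not isolated)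
18 | ethylzinc alkoxide of (3Z,8R)-4-chloro-1-[(2S)-2,8-dimethyl-6-(triisopropylsilyloxy)chroman-2-yl]-8-hydroxy-8,12-dimethyltrideca-3,11-dien-7-one | CC(C)=CCC[C@@](C)(O[Zn]CC)C(=O)CC/C(Cl)=C/CC[C@@]1(C)CCc2cc(O[Si](C(C)C)(C(C)C)C(C)C)cc(C)c2O1 | intermediate (not isolated)
19 | (3E,8R)-1-[(2S)-2,8-dimethyl-6-(triisopropylsilyloxy)chroman-2-yl]-8-hydroxy-4,8,12-trimethyltrideca-3,11-dien-7-one | CC(C)=CCC[C@@](C)(O)C(=O)CC/C(C)=C/CC[C@@]1(C)CCc2cc(O[Si](C(C)C)(C(C)C)C(C)C)cc(C)c2O1 | intermediate
20 | (3E,7S,8R)-1-[(2S)-2,8-dimethyl-6-(triisopropylsilyloxy)chroman-2-yl]-4,8,12-trimethyltrideca-3,11-diene-7,8-diol | CC(C)=CCC[C@@](C)(O)[C@@H](O)CC/C(C)=C/CC[C@@]1(C)CCc2cc(O[Si](C(C)C)(C(C)C)C(C)C)cc(C)c2O1 | intermediate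
21 | (2S)-2-[(3E,7S,8R)-7,8-dihydroxy-4,8,12-trimethyltrideca-3,11-dien-1-yl]-2,8-dimethylchroman-6-ol | CC(C)=CCC[C@@](C)(O)[C@@H](O)CC/C(C)=C/CC[C@@]1(C)CCc2cc(O)cc(C)c2O1 | target

## Step count and risks

Total steps: 11 (steps 1–6 for the chroman fragment, 7–8 for the cyclopropanol, 9–11 for the endgame).
Longest linear sequence: 9 steps (1 → 2 → 3 → 6 → 7 → 9 → 10 → 19 → 20 → 21).

The three steps most likely to fail:

**Step 9 (homoenolate coupling and methylation in one pot).** Ethyl transfer from zinc, β-hydride loss from the alkylpalladium homoenolate, or incomplete trans-selectivity could erode yield or alkene geometry. The fallback sets out from 10 (and uses 16) and comes back at 19, fixing the geometry before the homoenolate is introduced. Treatment of 10 with nBuLi (2.2 equiv, THF, −78 °C) and then MeI gives the methyl alkyne {[(2S)-2,8-dimethyl-2-(pent-3-yn-1-yl)chroman-6-yl]oxy}triisopropylsilane F1. Syn-hydrozirconation with excess Cp2Zr(H)Cl (zirconium settles on the methyl-bearing carbon) followed by I2 gives the vinyl iodide {[(2S)-2-[(3E)-4-iodopent-3-en-1-yl]-2,8-dimethylchroman-6-yl]oxy}triisopropylsilane F2. This single, geometry-defined electrophile is then coupled with cyclopropanol 16 by zinc-free palladium-catalysed ring-opening cross-coupling (Pd(OAc)2, XPhos, Cs2CO3, toluene, 80 °C) to reach 19, at the cost of two extra steps.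

**Step 4 (C–O ring closure on a hindered, electron-rich aryl chloride).** Oxidative addition may be too slow. The fallback sets out from 1 (and uses alkylborane 5 from 4) and comes back at 7, using a more reactive halide and a copper-mediated closure. Para-bromination of 1 (NBS, MeCN, 0 °C) gives 3,4-dibromo-5-methylphenol F3, and silylation gives (3,4-dibromo-5-methylphenoxy)triisopropylsilane F4. B-alkyl Suzuki coupling of 5 at the less hindered, less electron-rich C3–Br gives (3S)-1-[2-bromo-3-methyl-5-(triisopropylsilyloxy)phenyl]-3,7-dimethyloct-6-en-3-ol F5. An Ullmann-type etherification (CuI, 3,4,7,8-tetramethyl-1,10-phenanthroline, Cs2CO3, toluene, 110 °C) then closes the ring to 7 with retention at C2.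

**Step 10 (7'S selectivity next to a free tertiary alcohol).** The free hydroxyl may perturb the oxazaborolidine model and lower the diastereomer ratio. The fallback sets out from 19 and comes back at 20 and changes the control element: instead of ignoring the hydroxyl it uses it as a directing group in a hydroxyl-directed, catalyst-controlled hydrogenation with RuCl2[(S)-binap] (1 mol %), H2 (50 atm), MeOH, 40 °C. The isolated trisubstituted alkenes are inert under these conditions, and the (S)-ligand is the one that maps onto 7'S for an α-hydroxy ketone. This fallback makes no new compound (entry F0).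

## Further compounds

F1 | step 9 | {[(2S)-2,8-dimethyl-2-(pent-3-yn-1-yl)chroman-6-yl]oxy}triisopropylsilane | CC#CCC[C@@]1(C)CCc2cc(O[Si](C(C)C)(C(C)C)C(C)C)cc(C)c2O1
F2 | step 9 | {[(2S)-2-[(3E)-4-iodopent-3-en-1-yl]-2,8-dimethylchroman-6-yl]oxy}triisopropylsilane | I/C(C)=C/CC[C@@]1(C)CCc2cc(O[Si](C(C)C)(C(C)C)C(C)C)cc(C)c2O1
F3 | step 4 | 3,4-dibromo-5-methylphenol | Cc1cc(O)cc(Br)c1Br
F4 | step 4 | (3,4-dibromo-5-methylphenoxy)triisopropylsilane | Cc1cc(O[Si](C(C)C)(C(C)C)C(C)C)cc(Br)c1Br
F5 | step 4 | (3S)-1-[2-bromo-3-methyl-5-(triisopropylsilyloxy)phenyl]-3,7-dimethyloct-6-en-3-ol | Cc1cc(O[Si](C(C)C)(C(C)C)C(C)C)cc(CC[C@@](C)(O)CCC=C(C)C)c1Br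
F0 | step 10 | none | none
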